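Going from 25 °C to 55 °C, the step that turns monomer in chains into over-reaction product speeds up 17 times, while the step that makes monomer in chains from free monomer and the living end speeds up 5.5 times, so heat quickens the loss more than the making.

    free monomer + initiator → living end + monomer in chains (k1 = 0.87 M⁻¹ s⁻¹, Ea1 = 46.0 kJ mol⁻¹)
    protic impurity + free monomer → quenched substrate (k2 = 390 M⁻¹ s⁻¹, Ea2 = 37.0 kJ mol⁻¹)
    free monomer + living end → monomer in chains + living end, rate k3*[living end]*[free monomer] (k3 = 580 M⁻¹ s⁻¹, Ea3 = 46.0 kJ mol⁻¹)
    monomer in chains → over-reaction product (k4 = 0.0099 s⁻¹, Ea4 = 77.0 kJ mol⁻¹)
    (constants at 40 °C)

common to all: free monomer 20 mM; protic impurity 0.400 mM; initiator 0.26 mol%; time 4.0 min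
- red: temperature 25 °C
- grey: temperature 55 °C
- ochre: temperature 40 °C
- violet: at 25 °C until 3.0 min, from then on at 55 °C

- the list of constants is for 40 °C, to be carried to other temperatures by the activation energies

- the best flask by amount of monomer in chains, in percent of the free monomer charged; "all alike" if 1.5 percentage points covers them all (red / grey / ochre / violet / all alike)
- amount of monomer in chains at the end, in percent of the free monomer charged, red
- amount of monomer in chains at the end, in percent of the free monomer charged, grey
- amount of monomer in chains at the end, in percent of the free monomer charged, ochre
- amount of monomer in chains at the end, in percent of the free monomer charged, violet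

Since you are asked what survives, count half-lives. Step 4 is first order, so at a given temperature c(monomer in chains) would, by that step alone, halve in a fixed time, whatever its size. Call this the half-life of a chain. Carried by its activation energy, it is 5.17 min at 25 °C, 1.17 min at 40 °C and 0.302 min at 55 °C.

Now divide the time in each flask by the half-life that holds there. Red lives through 0.774 half-lives, ochre 3.43 and grey 13.2. Violet, with its two stretches added, lives through 3.89. My own reckoning ranks the flasks by the share of a chain born at the start that is still there at the end, and this gives red. I commit to no finer figure, since chains born later live through fewer half-lives.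

The forecast also names red, with red at 56%, grey at 0.08%, ochre at 21% and violet at 14%, on the ground that “heat mostly destroys product”. The simulation gives red as the best flask, with red at 56.5%, grey at 0.0786%, ochre at 20.9% and violet at 14.1%.

Read violet's 14.1% with the half-life. At 3.00 min, when it was heated, violet held 48.2% monomer in chains beside 40.7% free monomer. Its hot stretch of 1.00 min is 3.31 half-lives of 0.302 min, so by this reckoning those chains shrink to 4.86%, and the other 9.2 percentage points of violet's figure are reckoned as chains made after the change and still standing at the end. In grey, the same half-life counts 6.62 half-lives between 2.00 min and 4.00 min. Reckoned by step 4 alone, that takes grey's 5.55% down to 0.0563%, and grey holds 0.0786%.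

The rate constants were drawn at random within sensible limits.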